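## Retrosynthetic overview

Locants are those of the target name: ring C1–C6, side chain C1′ and C2′.

1. Target ⇐ chloro diol: both C–Br bonds are made last by one double Appel bromination (C6 with inversion, C2′ primary).
2. Chloro diol ⇐ cyclohexenyl oxirane: C1′–Cl by hydroxyl-directed chloride opening of the allylic epoxide carbon (inversion).
3. Cyclohexene (the only ring) ⇐ acyclic 1,7-diene by ring-closing metathesis (C1=C2).
4. Diene ⇐ fragment A, (3S)-3-chloro-2,2-dimethylhex-5-enal, plus fragment B, (2S)-2-(1-bromoethenyl)oxirane, joined at C1–C6 by a nickel-catalysed, chromium-mediated alkenyl–aldehyde coupling that also sets the C6 carbinol.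
5. Fragment A ⇐ methyl isobutyrate (formylation, asymmetric allylation, Appel chlorination, partial reduction); fragment B ⇐ acrolein (bromination, dehydrobromination, sulfur-ylide epoxidation, hydrolytic kinetic resolution).

Assumption: the facial senses of (R)-TRIP, of (R,R)-(salen)Co(OAc) and of the oxazoline–sulfonamide ligand are taken by analogy with their standard substrates; if one is reversed, the antipodal catalyst is used and nothing else changes.

## Route

Step 1
Reactants: 1 methyl 2-methylpropanoate (methyl isobutyrate)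
Product: 3 methyl 2,2-dimethyl-3-oxopropanoate, via lithium ester enolate 2 (not isolated)
Conditions: LiN(iPr)2, THF, −78 °C; HCO2Me, −78 °C; AcOH quench at −78 °C
Reagents that add atoms: methyl formate, COC=O
Why: Crossed Claisen formylation of a fully substituted ester enolate; the lithium hemiacetalate survives at −78 °C until the quench and the product has no α-hydrogen, so over-addition and self-condensation are suppressed; no stereocentre is formed.

Step 2
Reactants: 3 methyl 2,2-dimethyl-3-oxopropanoate
Product: 4 methyl (3R)-3-hydroxy-2,2-dimethylhex-5-enoate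
Conditions: allylB(pin) (1.2 equiv), (R)-TRIP (5 mol%), toluene, −30 °C; aqueous work-up
Reagents that add atoms: allylboronic acid pinacol ester, C=CCB1OC(C)(C)C(C)(C)O1
Why: Chiral phosphoric acid-catalysed asymmetric allylboration through a closed chair transition state in which the acid binds the boronate oxygen and the formyl hydrogen; the (R)-catalyst delivers allyl to the Re face of the non-enolisable aldehyde and sets the (3R) carbinol.

Step 3
Reactants: 4 methyl (3R)-3-hydroxy-2,2-dimethylhex-5-enoate
Product: 5 methyl (3S)-3-chloro-2,2-dimethylhex-5-enoate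
Conditions: PPh3, CCl4, MeCN, 60 °C
Reagents that add atoms: carbon tetrachloride, ClC(Cl)(Cl)Cl
Why: Appel chlorination, in which chloride displaces the alkoxyphosphonium by SN2 with inversion (3R to 3S); the electron-poor quaternary ester carbon next to the reacting centre disfavours ionisation and methyl shift, and there is no α-hydrogen for elimination into conjugation.

Step 4
Reactants: 5 methyl (3S)-3-chloro-2,2-dimethylhex-5-enoate
Product: 6 (3S)-3-chloro-2,2-dimethylhex-5-enal
Conditions: iBu2AlH (1.05 equiv), CH2Cl2, −78 °C; aq. potassium sodium tartrate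
Reagents that add atoms: none
Why: Partial ester reduction; the aluminium hemiacetal of this α-quaternary ester persists at −78 °C and releases the aldehyde only on work-up, while the secondary chloride and the alkene are inert and the stereocentre is untouched.

Step 5
Reactants: 7 prop-2-enal (acrolein)
Product: 8 rac-2,3-dibromopropanal
Conditions: Br2, CH2Cl2, −78 to 0 °C
Reagents that add atoms: bromine, BrBr
Why: Electrophilic anti addition of bromine to the C=C bond of the enal; the racemic stereocentre is removed in the next step.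

Step 6
Reactants: 8 rac-2,3-dibromopropanal
Product: 9 2-bromoprop-2-enal
Conditions: Et3N, CH2Cl2, 0 °C
Reagents that add atoms: none
Why: E1cB dehydrobromination; the amine removes the acidic α-hydrogen and the β-bromide leaves, giving the α-bromo enal regiospecifically.

Step 7
Reactants: 9 2-bromoprop-2-enal
Product: 10 rac-2-(1-bromoethenyl)oxirane
Conditions: Me3S+ I−, KOtBu, DMSO–THF, −10 °C; then 9, −10 to 0 °C
Reagents that add atoms: trimethylsulfonium iodide, C[S+](C)C.[I-]
Why: Corey–Chaykovsky epoxidation; the unstabilised sulfonium methylide adds 1,2 to the aldehyde and the betaine closes to the terminal epoxide, leaving the vinylic bromide untouched; the product is racemic.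

Step 8
Reactants: 10 rac-2-(1-bromoethenyl)oxirane
Product: 11 (2S)-2-(1-bromoethenyl)oxirane
Conditions: (R,R)-(salen)Co(OAc) (0.5 mol%), H2O (0.55 equiv), THF (minimum), 0 °C to rt; distillation
Reagents that add atoms: none
Why: Jacobsen hydrolytic kinetic resolution of a terminal epoxide; the cooperative two-cobalt mechanism hydrolyses the (R)-enantiomer at the CH2 terminus and leaves the (S)-epoxide in high ee at about 55% conversion, which sets the future C1′ stereocentre.

Step 9
Reactants: 6 (3S)-3-chloro-2,2-dimethylhex-5-enal; 11 (2S)-2-(1-bromoethenyl)oxirane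
Product: 12 (3R,5S)-5-chloro-4,4-dimethyl-2-[(2R)-oxiran-2-yl]octa-1,7-dien-3-ol
Conditions: CrCl2 (4 equiv), NiCl2 (5 mol%), N-[2-(4-isopropyl-4,5-dihydrooxazol-2-yl)-6-methylphenyl]methanesulfonamide (Re-face-selective enantiomer, 4.4 equiv), Et3N (4.4 equiv), THF, 0 °C to rt
Reagents that add atoms: none
Why: Proposed new method: a nickel-catalysed, chromium-mediated (Nozaki–Hiyama–Kishi) alkenylation in which the alkenyl donor is a 1-bromovinyl oxirane, a donor class with a strained allylic C–O bond β to the carbon–metal bond that has not been used in this coupling; zerovalent nickel inserts into the C(sp2)–Br bond, the alkenyl group passes to trivalent chromium, and the covalent, weakly basic alkenyl–chromium bond should add to the aldehyde faster than it eliminates the β-oxygen to an allenyl alkoxide, as it does with 2-haloallylic ethers and acetals; the amine-buffered medium without silyl chloride is poor in Lewis-acidic chloride so the epoxide should survive; the sulfonamide-bound chromium delivers the alkenyl group to the Re face of 6, overrides the weak 1,3-induction of the β-chloride and sets the (3R) carbinol while forming the C1–C6 bond (the oxirane descriptor changes from 2S to 2R only because bromine leaves the CIP ranking); the closest known reaction is the ligand-controlled asymmetric Nozaki–Hiyama–Kishi coupling of 2-alkoxyallylic alkenyl halides with α-branched aldehydes.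

Step 10
Reactants: 12 (3R,5S)-5-chloro-4,4-dimethyl-2-[(2R)-oxiran-2-yl]octa-1,7-dien-3-ol
Product: 13 (1R,5S)-5-chloro-6,6-dimethyl-2-[(2R)-oxiran-2-yl]cyclohex-2-en-1-ol
Conditions: second-generation Grubbs catalyst (5 mol%), CH2Cl2 (0.005 M), 40 °C
Reagents that add atoms: none
Why: Ring-closing metathesis of the terminal alkene onto the 1,1-disubstituted alkene closes the six-membered ring with loss of ethene and gives the trisubstituted C1=C2 bond; the free allylic hydroxyl is tolerated and no stereocentre is touched.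

Step 11
Reactants: 13 (1R,5S)-5-chloro-6,6-dimethyl-2-[(2R)-oxiran-2-yl]cyclohex-2-en-1-ol
Product: 14 (1S,5S)-5-chloro-2-[(1S)-1-chloro-2-hydroxyethyl]-6,6-dimethylcyclohex-2-en-1-ol
Conditions: ClTi(OiPr)3 (1.5 equiv), CH2Cl2, −20 to 0 °C; aq. tartaric acid
Reagents that add atoms: chlorotitanium triisopropoxide, CC(C)O[Ti](Cl)(OC(C)C)OC(C)C
Why: Titanium-mediated, hydroxyl-directed chloride opening of an epoxy alcohol; the ring alkoxide and the epoxide oxygen chelate titanium, the activated allylic C–O bond is cleaved by chloride anti to oxygen, and the (2R)-oxirane carbon becomes the (1S)-chloride by inversion (the ring carbinol descriptor changes from 1R to 1S only through the CIP ranking).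

Step 12
Reactants: 14 (1S,5S)-5-chloro-2-[(1S)-1-chloro-2-hydroxyethyl]-6,6-dimethylcyclohex-2-en-1-ol
Product: 15 (4S,6R)-6-bromo-1-[(1S)-2-bromo-1-chloroethyl]-4-chloro-5,5-dimethylcyclohex-1-ene
Conditions: PPh3 (2.5 equiv), CBr4 (2.5 equiv), CH2Cl2, −20 to 0 °C, diol added to the preformed reagent
Reagents that add atoms: carbon tetrabromide, BrC(Br)(Br)Br
Why: Double Appel bromination; the primary hydroxyl is displaced by SN2, and the allylic ring hydroxyl is displaced by SN2 with inversion (1S carbinol to 6R bromide, pseudoaxial and trans to the C4 chloride); the reacting ring carbon has no β-hydrogen (quaternary C5, vinylic C1), so elimination cannot compete.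

## Compound list

1 | methyl 2-methylpropanoate | COC(=O)C(C)C | starting material
2 | lithium 1-methoxy-2-methylprop-1-en-1-olate (lithium ester enolate) | COC(=C(C)C)O[Li] | intermediate (not isolated)
3 | methyl 2,2-dimethyl-3-oxopropanoate | COC(=O)C(C)(C)C=O | intermediate
4 | methyl (3R)-3-hydroxy-2,2-dimethylhex-5-enoate | C=CC[C@@H](O)C(C)(C)C(=O)OC | intermediate
5 | methyl (3S)-3-chloro-2,2-dimethylhex-5-enoate | C=CC[C@H](Cl)C(C)(C)C(=O)OC | intermediate
6 | (3S)-3-chloro-2,2-dimethylhex-5-enal | C=CC[C@H](Cl)C(C)(C)C=O | intermediate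
7 | prop-2-enal | C=CC=O | starting material
8 | rac-2,3-dibromopropanal | O=CC(Br)CBr | intermediate
9 | 2-bromoprop-2-enal | C=C(Br)C=O | intermediate
10 | rac-2-(1-bromoethenyl)oxirane | C=C(Br)C1CO1 | intermediate
11 | (2S)-2-(1-bromoethenyl)oxirane | C=C(Br)[C@@H]1CO1 | intermediate
12 | (3R,5S)-5-chloro-4,4-dimethyl-2-[(2R)-oxiran-2-yl]octa-1,7-dien-3-ol | C=CC[C@H](Cl)C(C)(C)[C@H](O)C(=C)[C@@H]1CO1 | intermediate
13 | (1R,5S)-5-chloro-6,6-dimethyl-2-[(2R)-oxiran-2-yl]cyclohex-2-en-1-ol | CC1(C)[C@@H](Cl)CC=C([C@@H]2CO2)[C@H]1O | intermediate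
14 | (1S,5S)-5-chloro-2-[(1S)-1-chloro-2-hydroxyethyl]-6,6-dimethylcyclohex-2-en-1-ol | CC1(C)[C@@H](Cl)CC=C([C@H](Cl)CO)[C@H]1O | intermediate
15 | (4S,6R)-6-bromo-1-[(1S)-2-bromo-1-chloroethyl]-4-chloro-5,5-dimethylcyclohex-1-ene | CC1(C)[C@@H](Cl)CC=C([C@H](Cl)CBr)[C@@H]1Br | target

## Step count and risks

Total step count: 12.
Longest linear sequence: 8 steps (steps 1–4, then 9–12; the sequence 5–8, then 9–12 is equally long).

The three steps most likely to fail:

**Step 9 (the proposed new coupling).** The epoxide may be opened by chromium chloride, or the alkenyl–chromium species may eliminate the β-oxygen to an allenol. The fallback uses known chemistry and sets out from 10 and 6.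
- The resolution of 10 is run with the antipodal (S,S)-(salen)Co(OAc), and the hydrolysis product (2S)-3-bromobut-3-ene-1,2-diol F1 is kept.
- 2,2-Dimethoxypropane with catalytic TsOH gives (4S)-4-(1-bromoethenyl)-2,2-dimethyl-1,3-dioxolane F2, an ordinary 2-alkoxyallylic alkenyl bromide.
- The standard ligand-controlled CrCl2/NiCl2 coupling of F2 with 6 gives (3R,5S)-5-chloro-2-[(4R)-2,2-dimethyl-1,3-dioxolan-4-yl]-4,4-dimethylocta-1,7-dien-3-ol F3.
- Ring-closing metathesis gives (1R,5S)-5-chloro-2-[(4R)-2,2-dimethyl-1,3-dioxolan-4-yl]-6,6-dimethylcyclohex-2-en-1-ol F4.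
- Aqueous acetic acid gives (1R,5S)-5-chloro-2-[(1R)-1,2-dihydroxyethyl]-6,6-dimethylcyclohex-2-en-1-ol F5.
- Primary-selective sulfonylation with 2,4,6-triisopropylbenzenesulfonyl chloride in pyridine gives (2R)-2-[(4S,6R)-4-chloro-6-hydroxy-5,5-dimethylcyclohex-1-en-1-yl]-2-hydroxyethyl 2,4,6-tri(propan-2-yl)benzenesulfonate F6.
- K2CO3 in MeOH closes the epoxide with retention at the secondary carbon, and the route is rejoined at 13.

**Step 11.** Chloride may attack the terminal epoxide carbon, add in conjugate fashion at C2, or lose stereochemical integrity through an allyl cation. The fallback sets out from 13 and installs bromide first.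
- TBSOTf and 2,6-lutidine give tert-butyl{[(1R,5S)-5-chloro-6,6-dimethyl-2-[(2R)-oxiran-2-yl]cyclohex-2-en-1-yl]oxy}dimethylsilane F7.
- Li2NiBr4 in THF opens the epoxide at the CH2 terminus to give (1R)-2-bromo-1-[(4S,6R)-6-{[tert-butyl(dimethyl)silyl]oxy}-4-chloro-5,5-dimethylcyclohex-1-en-1-yl]ethan-1-ol F8.
- PPh3 and N-chlorosuccinimide chlorinate with inversion to give tert-butyl{[(1S,5S)-2-[(1S)-2-bromo-1-chloroethyl]-5-chloro-6,6-dimethylcyclohex-2-en-1-yl]oxy}dimethylsilane F9.
- HF·pyridine gives (1S,5S)-2-[(1S)-2-bromo-1-chloroethyl]-5-chloro-6,6-dimethylcyclohex-2-en-1-ol F10.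
- PPh3 and CBr4 convert F10 into 15, where the route is rejoined.

**Step 12.** The 1,4-diol may close to a cyclic ether once the primary oxygen is activated, and bromide may enter at C2 by SN2′ instead of at the hindered C6. The fallback sets out from 13 and reverses the order of halogen introduction, so that no diol ever meets the phosphonium reagent.
- PPh3 and CBr4 at −20 °C (epoxide inert) give (2R)-2-[(4S,6S)-6-bromo-4-chloro-5,5-dimethylcyclohex-1-en-1-yl]oxirane F11.
- Anhydrous HCl in Et2O at −78 °C opens the allylic epoxide carbon with inversion to give (2S)-2-[(4S,6R)-6-bromo-4-chloro-5,5-dimethylcyclohex-1-en-1-yl]-2-chloroethan-1-ol F12.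
- PPh3 and CBr4 brominate the primary alcohol, and the route is rejoined at 15.

## Further compounds

F1 | step 9 | (2S)-3-bromobut-3-ene-1,2-diol | C=C(Br)[C@@H](O)CO
F2 | step 9 | (4S)-4-(1-bromoethenyl)-2,2-dimethyl-1,3-dioxolane | C=C(Br)[C@@H]1COC(C)(C)O1
F3 | step 9 | (3R,5S)-5-chloro-2-[(4R)-2,2-dimethyl-1,3-dioxolan-4-yl]-4,4-dimethylocta-1,7-dien-3-ol | C=CC[C@H](Cl)C(C)(C)[C@H](O)C(=C)[C@@H]1COC(C)(C)O1
F4 | step 9 | (1R,5S)-5-chloro-2-[(4R)-2,2-dimethyl-1,3-dioxolan-4-yl]-6,6-dimethylcyclohex-2-en-1-ol | CC1(C)[C@@H](Cl)CC=C([C@@H]2COC(C)(C)O2)[C@H]1O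
F5 | step 9 | (1R,5S)-5-chloro-2-[(1R)-1,2-dihydroxyethyl]-6,6-dimethylcyclohex-2-en-1-ol | CC1(C)[C@@H](Cl)CC=C([C@@H](O)CO)[C@H]1O
F6 | step 9 | (2R)-2-[(4S,6R)-4-chloro-6-hydroxy-5,5-dimethylcyclohex-1-en-1-yl]-2-hydroxyethyl 2,4,6-tri(propan-2-yl)benzenesulfonate | CC1(C)[C@@H](Cl)CC=C([C@@H](O)COS(=O)(=O)c2c(C(C)C)cc(C(C)C)cc2C(C)C)[C@H]1O
F7 | step 11 | tert-butyl{[(1R,5S)-5-chloro-6,6-dimethyl-2-[(2R)-oxiran-2-yl]cyclohex-2-en-1-yl]oxy}dimethylsilane | CC1(C)[C@@H](Cl)CC=C([C@@H]2CO2)[C@H]1O[Si](C)(C)C(C)(C)C
F8 | step 11 | (1R)-2-bromo-1-[(4S,6R)-6-{[tert-butyl(dimethyl)silyl]oxy}-4-chloro-5,5-dimethylcyclohex-1-en-1-yl]ethan-1-ol | CC1(C)[C@@H](Cl)CC=C([C@@H](O)CBr)[C@H]1O[Si](C)(C)C(C)(C)C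
F9 | step 11 | tert-butyl{[(1S,5S)-2-[(1S)-2-bromo-1-chloroethyl]-5-chloro-6,6-dimethylcyclohex-2-en-1-yl]oxy}dimethylsilane | CC1(C)[C@@H](Cl)CC=C([C@H](Cl)CBr)[C@H]1O[Si](C)(C)C(C)(C)C
F10 | step 11 | (1S,5S)-2-[(1S)-2-bromo-1-chloroethyl]-5-chloro-6,6-dimethylcyclohex-2-en-1-ol | CC1(C)[C@@H](Cl)CC=C([C@H](Cl)CBr)[C@H]1O
F11 | step 12 | (2R)-2-[(4S,6S)-6-bromo-4-chloro-5,5-dimethylcyclohex-1-en-1-yl]oxirane | CC1(C)[C@@H](Cl)CC=C([C@@H]2CO2)[C@@H]1Br
F12 | step 12 | (2S)-2-[(4S,6R)-6-bromo-4-chloro-5,5-dimethylcyclohex-1-en-1-yl]-2-chloroethan-1-ol | CC1(C)[C@@H](Cl)CC=C([C@H](Cl)CO)[C@@H]1Br
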